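**Plan**

1. Iridoid numbering is used: C1 acetal carbon, O2 ring oxygen, C3=C4 enol ether, C5 and C9 ring-fusion carbons, C6 to C8 in ring B (the cyclopentene), C10 on C8, C11 on C4; ring A is the pyran; β is the face of H9, α the other face.
2. Retrosynthesis: the ester C–O bonds at C1, C7, C10 and C11 are cut first, then C4–C11 (coupling of a C4 enol triflate), then the C7 carbinol and the C5=C6 bond are traced back to a C7,C8-diol, and last the two ring B bonds C8–C9 and C5–C6 are cut.
3. Enabling feature: the acetal carbon C1 is bonded to the fusion carbon C9, so a 6-silyloxy-2H-pyran-3(6H)-one already holds ring A, C1 and an enone whose C=C is C5=C9; a three-carbon unit can be annulated across C9 and C5 to close ring B in one step.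
4. Forward: ring A by Achmatowicz oxidation of furfuryl alcohol; ring B by phosphine-catalysed (3+2) annulation with ethyl buta-2,3-dienoate; then C4 enol triflate, C10 reduction and esterification, C7/C8 dihydroxylation, oxidation to the C7 ketone with C5=C6 dehydrogenation, C11 by Stille coupling, acyl exchange at C1, C7 reduction and esterification.
5. Stereochemistry: C1 comes from the resolved silyl acetal and sends the annulation to its opposite face (C9, then C5 by cis ring closure); C8 is set by dihydroxylation on the convex β face; C7 by hydride addition to the C7 ketone from the β face; C1 is set again, under control of the C8 substituents, when the lactol is acylated.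

Key step: step 4

Remark on the chemistry: lactol 18 is written as its β-anomer; the anomers interconvert by ring opening, and the C1 configuration of the target is fixed only in step 14.

**Route**

Step 1
Reactants: 1 furfuryl alcohol
Product: 2 racemic 6-hydroxy-2H-pyran-3(6H)-one
Conditions: mCPBA, CH2Cl2, 0 °C
Reagents that add atoms: mCPBA, O=C(OO)c1cccc(Cl)c1
Why: Achmatowicz oxidative ring expansion, in which oxidation of the furan, opening to the cis-enedione and lactol closure should give the pyranone with a racemic lactol carbon.

Step 2
Reactants: 2 racemic 6-hydroxy-2H-pyran-3(6H)-one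
Product: 3 racemic 6-(tert-butyldimethylsilyloxy)-2H-pyran-3(6H)-one
Conditions: TBSCl, imidazole, CH2Cl2, 0 °C
Reagents that add atoms: tert-butyldimethylsilyl chloride, CC(C)(C)[Si](C)(C)Cl
Why: O-silylation of the lactol, which locks the acetal so that it can no longer racemise by ring opening.

Step 3
Reactants: 3 racemic 6-(tert-butyldimethylsilyloxy)-2H-pyran-3(6H)-one
Product: 4 (S)-6-(tert-butyldimethylsilyloxy)-2H-pyran-3(6H)-one
Conditions: preparative supercritical-fluid chromatography on an amylose tris(3,5-dimethylphenylcarbamate) stationary phase, CO2/iPrOH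
Reagents that add atoms: none
Why: Resolution of enantiomers on a chiral stationary phase, in which no bond changes, the (S)-enantiomer is collected and the silyl acetal is configurationally stable.

Step 4
Reactants: 4 (S)-6-(tert-butyldimethylsilyloxy)-2H-pyran-3(6H)-one; 5 ethyl buta-2,3-dienoate
Product: 6 cis-fused keto ester (4-oxo; C7=C8 with CO2Et on C8; 1-OTBS β; H5 and H9 β)
Conditions: PBu3 (10 mol %), toluene, rt, slow addition of 5
Reagents that add atoms: none
Why: Lu-type phosphine-catalysed (3+2) annulation: PBu3 adds to the central carbon of 5, the α-carbon of the resulting phosphonium dienolate attacks C9 (the enone β-carbon) to form C8–C9, and the C4 enolate then closes ring B by attack of C5 on the terminal carbon of the vinylphosphonium to form C5–C6, a 5-endo-trig closure, after which proton shift and loss of PBu3 leave the C7=C8 double bond bearing the ester. The closest known reaction type is the phosphine-catalysed allenoate annulation of cyclic enones, which has been run on 6-oxy-2H-pyran-3(6H)-ones. C9 is set by attack anti to the pseudoaxial C1 silyloxy group, so that H9 ends up cis to the C1 oxygen; C5 is set by the ring closure itself, because the three-carbon unit can bridge only one face of the enone, which gives the cis fusion. The step needs α- over γ-regioselectivity and facial selectivity: the unsubstituted, unhindered C9 allows bond formation at the α-carbon of the dienolate, and the acetal substituent blocks one face. Slow addition of 5 should hold back its phosphine-induced oligomerisation.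

Step 5
Reactants: 6 cis-fused keto ester
Product: 8 C4 enol triflate ethyl ester (C3=C4), via potassium enolate 7 (not isolated)
Conditions: KN(SiMe3)2, THF, −78 °C; then PhNTf2, −78 to 0 °C
Reagents that add atoms: N-phenylbis(trifluoromethanesulfonimide), O=S(=O)(N(c1ccccc1)S(=O)(=O)C(F)(F)F)C(F)(F)F
Why: Kinetic enolisation and O-sulfonylation (enol triflate formation), in which the base should take a proton from the unhindered C3 methylene, acidified by O2, rather than from the ring-fusion methine at C5, so that the C3=C4 triflate forms and the ketone is masked for the reduction and oxidation steps that follow.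

Step 6
Reactants: 8 C4 enol triflate ethyl ester
Product: 9 allylic alcohol (C10 hydroxyl)
Conditions: iBu2AlH, CH2Cl2, −78 °C; aqueous potassium sodium tartrate work-up
Reagents that add atoms: none
Why: 1,2-Reduction of the conjugated ester to the allylic alcohol with an aluminium hydride, the enol triflate and the silyl acetal being inert at −78 °C and no ketone being left to interfere.

Step 7
Reactants: 9 allylic alcohol; 10 isovaleric anhydride
Product: 11 C10 isovalerate
Conditions: Et3N, DMAP (cat.), CH2Cl2, 0 °C
Reagents that add atoms: none
Why: DMAP-catalysed acylation of the only free hydroxyl, a primary allylic alcohol.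

Step 8
Reactants: 11 C10 isovalerate
Product: 12 7β,8β-diol
Conditions: OsO4 (3 mol %), N-methylmorpholine N-oxide, acetone/H2O, 0 °C to rt
Reagents that add atoms: osmium tetroxide, O=[Os](=O)(=O)=O; N-methylmorpholine N-oxide, C[N+]1([O-])CCOCC1; water, O
Why: Catalytic osmium tetroxide syn-dihydroxylation, in which the oxidant should add to the trisubstituted C7=C8 bond from the convex β face of the cis-fused bicycle (the face of H5 and H9), setting the C8 hydroxyl β as in the target and the C7 hydroxyl β (a centre that is oxidised in the next step), while the C3=C4 bond, deactivated by the triflate, should react more slowly.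

Step 9
Reactants: 12 7β,8β-diol
Product: 14 dienone triflate (C5=C6 conjugated to the C7 ketone; 8β-hydroxyl), via alpha-ketol 13 (not isolated)
Conditions: IBX (2-iodoxybenzoic acid, 1.5 equiv), DMSO, rt; then IBX (2 equiv), 4-methoxypyridine N-oxide, rt to 40 °C
Reagents that add atoms: none
Why: Alcohol oxidation followed by ketone dehydrogenation with the pentavalent iodine reagent, which oxidises the secondary alcohol of a 1,2-diol to the α-ketol without C–C cleavage and can then dehydrogenate the C7 ketone only across C5–C6, because C8 is quaternary and H5 is the sole β-hydrogen of the C6 enol.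

Step 10
Reactants: 14 dienone triflate; 15 (tributylstannyl)methanol
Product: 16 C11 alcohol (hydroxymethyl on C4)
Conditions: Pd(PPh3)4 (10 mol %), LiCl, 1,4-dioxane, 90 °C
Reagents that add atoms: none
Why: Stille cross-coupling, in which zerovalent palladium inserts into the electron-poor C4–OTf bond, LiCl assists transmetalation and the α-oxygenated methylene group is transferred from tin in preference to butyl to form C4–C11 without touching a stereocentre.

Step 11
Reactants: 16 C11 alcohol
Product: 17 C11 acetate
Conditions: Ac2O, pyridine, DMAP (cat.), CH2Cl2, 0 °C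
Reagents that add atoms: acetic anhydride, CC(=O)OC(C)=O
Why: Acylation of the primary allylic alcohol, the tertiary C8 hydroxyl being too hindered to react under these conditions.

Step 12
Reactants: 17 C11 acetate
Product: 18 lactol (1-hydroxyl β)
Conditions: HF·pyridine, pyridine, THF, 0 °C
Reagents that add atoms: none
Why: Fluoride cleavage of the silyl acetal at a stage where O2 is conjugated through C3=C4–C5=C6 to the C7 ketone, a push-pull aglycone that should be stable as its cyclic hemiacetal and should rest as the β-anomer because the α face of C1 is crowded by the C10 acyloxymethyl group on C8.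

Step 13
Reactants: 19 3-hydroxy-3-methylbutanoic acid
Product: 21 3-acetoxy-3-methylbutanoic acid, via mixed anhydride 20 (not isolated)
Conditions: Ac2O, DMAP (cat.), pyridine, CH2Cl2, rt; then H2O
Reagents that add atoms: acetic anhydride, CC(=O)OC(C)=O
Why: DMAP-catalysed acetylation of the tertiary alcohol, in which the carboxyl group is carried as its mixed anhydride and is released again by water at the acetyl carbonyl during work-up.

Step 14
Reactants: 18 lactol; 21 3-acetoxy-3-methylbutanoic acid
Product: 22 C1 ester with C7 ketone
Conditions: N,N'-dicyclohexylcarbodiimide, DMAP (cat.), CH2Cl2, −20 to 0 °C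
Reagents that add atoms: none
Why: Steglich esterification of the lactol hydroxyl, a coupling that is established for β-acyloxy acids, in which the equatorial β-lactol should be acylated so that the C1 oxygen is fixed cis to H9, while the tertiary C8 hydroxyl does not react.

Step 15
Reactants: 22 C1 ester with C7 ketone
Product: 23 7α-alcohol
Conditions: NaBH4, CeCl3·7H2O, MeOH, −78 to −40 °C
Reagents that add atoms: none
Why: Luche 1,2-reduction of the dienone, in which hydride should reach C7 from the β face, next to the small C8 hydroxyl and H9 and away from the C10 acyloxymethyl group, placing the new hydroxyl α and trans to the C8 hydroxyl as in the target, the esters being untouched at this temperature.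

Step 16
Reactants: 23 7α-alcohol; 10 isovaleric anhydride
Product: 24 CNP0331701.2
Conditions: Et3N, DMAP (cat.), CH2Cl2, 0 °C
Reagents that add atoms: none
Why: DMAP-catalysed acylation of the secondary allylic C7 alcohol, in which the tertiary C8 hydroxyl stays free and an isovaleryl shift between O10 and O7 before acylation would lead to the same product.

**Compound list**

1 | furfuryl alcohol | OCc1ccco1 | starting material
2 | racemic 6-hydroxy-2H-pyran-3(6H)-one | O=C1C=CC(O)OC1 | intermediate
3 | racemic 6-(tert-butyldimethylsilyloxy)-2H-pyran-3(6H)-one | O=C1C=CC(O[Si](C)(C)C(C)(C)C)OC1 | intermediate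
4 | (S)-6-(tert-butyldimethylsilyloxy)-2H-pyran-3(6H)-one | O=C1C=C[C@H](O[Si](C)(C)C(C)(C)C)OC1 | intermediate
5 | ethyl buta-2,3-dienoate | C=C=CC(=O)OCC | starting material
6 | cis-fused keto ester: (1S)-1-silyloxy (β), 4-oxo, H5 and H9 β, C7=C8, CO2Et on C8 | O=C1CO[C@@H](O[Si](C)(C)C(C)(C)C)[C@H]2[C@@H]1CC=C2C(=O)OCC | intermediate
7 | potassium C3=C4 enolate of 6 | [K+].[O-]C1=CO[C@@H](O[Si](C)(C)C(C)(C)C)[C@H]2[C@@H]1CC=C2C(=O)OCC | intermediate
8 | C4 enol triflate (C3=C4) of 6, ethyl ester on C8 | FC(F)(F)S(=O)(=O)OC1=CO[C@@H](O[Si](C)(C)C(C)(C)C)[C@H]2[C@@H]1CC=C2C(=O)OCC | intermediate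
9 | allylic alcohol: C4 enol triflate, CH2OH (C10) on C8 | FC(F)(F)S(=O)(=O)OC1=CO[C@@H](O[Si](C)(C)C(C)(C)C)[C@H]2[C@@H]1CC=C2CO | intermediate
10 | isovaleric anhydride (3-methylbutanoic anhydride) | CC(C)CC(=O)OC(=O)CC(C)C | starting material
11 | C10 isovalerate of 9 | FC(F)(F)S(=O)(=O)OC1=CO[C@@H](O[Si](C)(C)C(C)(C)C)[C@H]2[C@@H]1CC=C2COC(=O)CC(C)C | intermediate
12 | 7β,8β-diol (C10 isovalerate α on C8) | FC(F)(F)S(=O)(=O)OC1=CO[C@@H](O[Si](C)(C)C(C)(C)C)[C@H]2[C@@H]1C[C@H](O)[C@@]2(O)COC(=O)CC(C)C | intermediate
13 | alpha-ketol: C7 ketone, 8β-hydroxyl | FC(F)(F)S(=O)(=O)OC1=CO[C@@H](O[Si](C)(C)C(C)(C)C)[C@H]2[C@@H]1CC(=O)[C@@]2(O)COC(=O)CC(C)C | intermediate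
14 | dienone triflate: C3=C4(OTf), C5=C6, C7 ketone, 8β-hydroxyl | FC(F)(F)S(=O)(=O)OC1=CO[C@@H](O[Si](C)(C)C(C)(C)C)[C@H]2C1=CC(=O)[C@@]2(O)COC(=O)CC(C)C | intermediate
15 | (tributylstannyl)methanol | OC[Sn](CCCC)(CCCC)CCCC | starting material
16 | C11 alcohol: CH2OH on C4, C7 ketone, 1-silyloxy β | OCC1=CO[C@@H](O[Si](C)(C)C(C)(C)C)[C@H]2C1=CC(=O)[C@@]2(O)COC(=O)CC(C)C | intermediate
17 | C11 acetate of 16 | CC(=O)OCC1=CO[C@@H](O[Si](C)(C)C(C)(C)C)[C@H]2C1=CC(=O)[C@@]2(O)COC(=O)CC(C)C | intermediate
18 | lactol: 1-hydroxyl β (cis to H9), C7 ketone | CC(=O)OCC1=CO[C@@H](O)[C@H]2C1=CC(=O)[C@@]2(O)COC(=O)CC(C)C | intermediate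
19 | 3-hydroxy-3-methylbutanoic acid | CC(C)(O)CC(=O)O | starting material
20 | acetic 3-acetoxy-3-methylbutanoic anhydride | CC(=O)OC(C)(C)CC(=O)OC(C)=O | intermediate
21 | 3-acetoxy-3-methylbutanoic acid | CC(=O)OC(C)(C)CC(=O)O | intermediate
22 | C1 (3-acetoxy-3-methylbutanoyl) ester (β), C7 ketone | CC(=O)OCC1=CO[C@@H](OC(=O)CC(C)(C)OC(C)=O)[C@H]2C1=CC(=O)[C@@]2(O)COC(=O)CC(C)C | intermediate
23 | 7α-alcohol of 22 (trans to the 8β-hydroxyl) | CC(=O)OCC1=CO[C@@H](OC(=O)CC(C)(C)OC(C)=O)[C@H]2C1=C[C@@H](O)[C@@]2(O)COC(=O)CC(C)C | intermediate
24 | CNP0331701.2 | CC(=O)OCC1=CO[C@@H](OC(=O)CC(C)(C)OC(C)=O)[C@H]2C1=C[C@@H](OC(=O)CC(C)C)[C@@]2(O)COC(=O)CC(C)C | target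

**Totals and risks**

Total step count: 16. Longest linear sequence: 15 steps (steps 1 to 12 and 14 to 16); step 13 is a one-step side branch.

The three steps most likely to fail:

Step 9. The one-pot oxidation and dehydrogenation may stall at the α-ketol, or the silyl acetal may be eroded during long contact with the acidic iodine reagent. The fallback sets out from diol 12 and replaces dehydrogenation by selenoxide elimination. The C7 alcohol is oxidised under Parikh–Doering conditions (SO3·pyridine, DMSO, iPr2NEt, 0 °C) and alpha-ketol 13 is isolated. Its dianion (LiN(SiMe3)2, 2.2 equiv, THF, −78 °C) is selenenylated with PhSeBr on the convex face to give the C6 β-phenylselanyl alpha-ketol F1. H2O2 and pyridine in CH2Cl2 at 0 °C give the selenoxide F2, whose syn-elimination can only involve H5, and the route is rejoined at dienone triflate 14.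

Step 14. The activated acyl donor may lose acetate by β-elimination to give the 3-methylbut-2-enoate, or the lactol may open and epimerise under the acyl-transfer catalyst before it is acylated. The fallback sets out from lactol 18 and activates the lactol instead of the acid. Cl3CCN and Cs2CO3 in CH2Cl2 at 0 °C give the C1 trichloroacetimidate F3. Acid 21 alone in CH2Cl2 then protonates the imidate, and its carboxylate should add to C1 from the open β face, as in the promoter-free synthesis of glycosyl esters from trichloroacetimidates. The route is rejoined at ester 22.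

Step 8. Osmylation of the C3=C4 enol triflate may compete with that of C7=C8 (loss of chemoselectivity). The fallback sets out from allylic alcohol 9 and uses hydrogen-bond-directed dihydroxylation (OsO4 cat., Me3NO·2H2O, CH2Cl2, rt). The C10 hydroxyl guides the amine-ligated osmium reagent to the neighbouring C7=C8 bond and should give the 7β,8β,10-triol F4. Acylation of its primary hydroxyl with one equivalent of 10 (2,4,6-collidine, CH2Cl2, −40 °C) rejoins the route at diol 12.

Further compounds
F1 | step 9 | C6 β-phenylselanyl alpha-ketol | FC(F)(F)S(=O)(=O)OC1=CO[C@@H](O[Si](C)(C)C(C)(C)C)[C@H]2[C@@H]1[C@H]([Se]c3ccccc3)C(=O)[C@@]2(O)COC(=O)CC(C)C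
F2 | step 9 | selenoxide of F1 | FC(F)(F)S(=O)(=O)OC1=CO[C@@H](O[Si](C)(C)C(C)(C)C)[C@H]2[C@@H]1[C@H]([Se](=O)c3ccccc3)C(=O)[C@@]2(O)COC(=O)CC(C)C
F3 | step 14 | C1 trichloroacetimidate of lactol 18 | CC(=O)OCC1=CO[C@@H](OC(=N)C(Cl)(Cl)Cl)[C@H]2C1=CC(=O)[C@@]2(O)COC(=O)CC(C)C
F4 | step 8 | 7β,8β,10-triol with C4 enol triflate | FC(F)(F)S(=O)(=O)OC1=CO[C@@H](O[Si](C)(C)C(C)(C)C)[C@H]2[C@@H]1C[C@H](O)[C@@]2(O)CO
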